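**Assumption:** the target has no stereocentre and no stereogenic double bond, so the achiral compound itself is the "single enantiomer"; the side chain is read as unbranched C23 (tricosyl).

## Retrosynthetic overview

1. Target 8 ⇐ photochemical ring contraction of 4-tricosylpyridine 1-oxide 5: pyridine C2 is extruded as the CHO group and N re-bonds to old C3. This replaces the usual alkylation/acylation and Vilsmeier formylation of a preformed pyrrole.
2. 5 ⇐ N-oxidation of 4-tricosylpyridine 4.
3. 4 ⇐ lateral lithiation of 4-methylpyridine 1 and SN2 alkylation with 1-bromodocosane 2 (C1 + C22 = C23).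
4. Ring order: the pyridine ring is bought; the pyrrole ring, the only ring of the target, is formed last by contracting it. Because C2 and C6 of 5 are equivalent, only the 3-alkyl-2-formyl isomer can form.

## Route

**Step 1**
Reactants: 1 4-methylpyridine, 2 1-bromodocosane
Product: 4 4-tricosylpyridine, via (pyridin-4-ylmethyl)lithium 3 (not isolated)
Conditions: 1 (1.3 equiv), LiN(iPr)2 (1.25 equiv), THF, −78 °C, 45 min; then 2 (1.0 equiv) in THF, −78 °C → rt, 12 h
Reagents that add atoms: none
Why: Lateral (aza-benzylic) deprotonation of 4-picoline by the lithium amide gives the picolyl anion 3, which undergoes clean SN2 alkylation with the unhindered primary bromide (excess anion and inverse stoichiometry limit dialkylation); no stereocentre is formed.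

**Step 2**
Reactants: 4 4-tricosylpyridine
Product: 5 4-tricosylpyridine 1-oxide
Conditions: mCPBA (1.2 equiv), CH2Cl2, 0 °C → rt, 4 h; aq. Na2SO3, then aq. K2CO3 wash
Reagents that add atoms: mCPBA (3-chloroperoxybenzoic acid), O=C(OO)c1cccc(Cl)c1
Why: Peracid N-oxidation (electrophilic oxygen transfer to the pyridine lone pair) is selective because the saturated chain is inert; no stereocentre is formed.

**Step 3**
Reactants: 5 4-tricosylpyridine 1-oxide
Product: 8 3-tricosyl-1H-pyrrole-2-carbaldehyde, via bicyclic oxaziridine 6 (not isolated), via 3-tricosyl-2H-pyrrole-2-carbaldehyde 7 (not isolated)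
Conditions: hν (254 nm, quartz, low-pressure Hg lamps), Cu(OTf)2 (2 equiv), degassed t-BuOH/MeCN 3:1 (2 mM in 5), 30 °C, stopped at ca. 80% conversion; recovered 5 recycled
Reagents that add atoms: none
Why: This is the photochemical ring contraction of a pyridine N-oxide to a 2-formylpyrrole, known for 4-methylpyridine 1-oxide in aqueous CuSO4 and run here in an organic medium with a soluble divalent copper salt for solubility: excitation closes the N-oxide to oxaziridine 6, N–O/C–N cleavage gives a copper-stabilised acyl vinylnitrene that re-closes from N to old C3 to give 7, and a 1,5-hydrogen shift aromatises 7 to 8, with only one regioisomer possible because C2 and C6 of 5 are equivalent; no stereocentre is formed (expected yield about 25–35%).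

## Compound list

1 | 4-methylpyridine (4-picoline) | Cc1ccncc1 | starting material
2 | 1-bromodocosane | CCCCCCCCCCCCCCCCCCCCCCBr | starting material
3 | (pyridin-4-ylmethyl)lithium | [Li]Cc1ccncc1 | intermediate
4 | 4-tricosylpyridine | CCCCCCCCCCCCCCCCCCCCCCCc1ccncc1 | intermediate
5 | 4-tricosylpyridine 1-oxide | CCCCCCCCCCCCCCCCCCCCCCCc1cc[n+]([O-])cc1 | intermediate
6 | 4-tricosyl-7-oxa-1-azabicyclo[4.1.0]hepta-2,4-diene (bicyclic oxaziridine; racemic, transient) | CCCCCCCCCCCCCCCCCCCCCCCC1=CC2ON2C=C1 | intermediate
7 | 3-tricosyl-2H-pyrrole-2-carbaldehyde (racemic, transient) | CCCCCCCCCCCCCCCCCCCCCCCC1=CC=NC1C=O | intermediate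
8 | 3-tricosyl-1H-pyrrole-2-carbaldehyde (achiral) | CCCCCCCCCCCCCCCCCCCCCCCc1cc[nH]c1C=O | target

## Summary

Total step count: 3. Longest linear sequence: 3 steps (1 → 4 → 5 → 8).

## Steps most likely to fail, with fallbacks

**Step 3 (highest risk).** The photo-contraction competes with deoxygenation back to 4 and with pyridone and hydroxypyridine formation. Product 8 absorbs in the same region and can be photolysed further, and the lipophilic substrate is outside the aqueous conditions under which the reaction is best known.

The fallback abandons the ring contraction and builds on a preformed pyrrole, setting out from 2 and returning at 8: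
- 2 is heated with PPh3 (MeCN, reflux) to give docosyl(triphenyl)phosphonium bromide F1.
- NaN(SiMe3)2 (THF, −78 → 0 °C) converts F1 into the ylide (docosylidene)triphenylphosphorane F2.
- Wittig reaction of F2 with commercial 1-(triisopropylsilyl)-1H-pyrrole-3-carbaldehyde (O=Cc1ccn([Si](C(C)C)(C(C)C)C(C)C)c1) gives 3-[(Z)-tricos-1-en-1-yl]-1-(triisopropylsilyl)-1H-pyrrole F3; the alkene geometry is irrelevant.
- Hydrogenation (H2, 1 atm, Pd/C, i.e. palladium metal on carbon, EtOAc/THF) gives 3-tricosyl-1-(triisopropylsilyl)-1H-pyrrole F4.
- Bu4NF in THF removes the silyl group to give 3-tricosyl-1H-pyrrole F5.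
- Vilsmeier–Haack formylation (POCl3, DMF, 0 °C; then aq. NaOAc, 60 °C) passes through N,N-dimethyl-1-(3-tricosyl-1H-pyrrol-2-yl)methaniminium chloride F6 and gives 8 as the major regioisomer (attack at C2 next to the alkyl group). The minor regioisomer is removed by chromatography.

**Step 1.** The waxy C22 bromide may precipitate at low temperature and react sluggishly, and the product's picolyl CH2 can be deprotonated again and dialkylated.

The fallback replaces SN2 alkylation by acylation and deoxygenation, setting out from 3 (made from 1 as in step 1, 2.2 equiv) and returning at 4: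
- 3 is acylated (Claisen-type, THF, −78 → 0 °C) with commercial methyl docosanoate (CCCCCCCCCCCCCCCCCCCCCC(=O)OC) to give, after aqueous work-up, 1-(pyridin-4-yl)tricosan-2-one F7.
- Wolff–Kishner (Huang-Minlon) reduction with N2H4·H2O and KOH in diethylene glycol (130 → 200 °C) proceeds through the hydrazone 4-(2-hydrazinylidenetricosyl)pyridine F8 and gives 4.

**Step 2.** The oxidation itself is reliable. The risk is practical: the N-oxide is a waxy amphiphile that forms emulsions and is hard to free from 3-chlorobenzoic acid, and any acid carried forward would divert the photolysis.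

The fallback installs the oxygen before the chain, so the long-chain compound is never oxidised. It sets out from 1 and returns at 5:
- 1 is oxidised (30% H2O2, AcOH, 70 °C) to 4-methylpyridine 1-oxide F9, which is purified by distillation or crystallisation.
- Thermodynamic lateral deprotonation with NaNH2 in liquid NH3/THF (−33 °C) gives sodium (1-oxidopyridin-1-ium-4-yl)methanide F10. This is the anion used in amide-mediated condensations of this N-oxide; alkyllithium bases are avoided because they metalate the ring at C2.
- Alkylation of F10 with 2 (added in THF, then NH3 allowed to evaporate, rt) gives 5 directly.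

## Further compounds

F1 | step 3 | docosyl(triphenyl)phosphonium bromide | CCCCCCCCCCCCCCCCCCCCCC[P+](c1ccccc1)(c1ccccc1)c1ccccc1.[Br-]
F2 | step 3 | (docosylidene)triphenylphosphorane | CCCCCCCCCCCCCCCCCCCCCC=P(c1ccccc1)(c1ccccc1)c1ccccc1
F3 | step 3 | 3-[(Z)-tricos-1-en-1-yl]-1-(triisopropylsilyl)-1H-pyrrole | CCCCCCCCCCCCCCCCCCCCC/C=C\c1ccn([Si](C(C)C)(C(C)C)C(C)C)c1
F4 | step 3 | 3-tricosyl-1-(triisopropylsilyl)-1H-pyrrole | CCCCCCCCCCCCCCCCCCCCCCCc1ccn([Si](C(C)C)(C(C)C)C(C)C)c1
F5 | step 3 | 3-tricosyl-1H-pyrrole | CCCCCCCCCCCCCCCCCCCCCCCc1cc[nH]c1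
F6 | step 3 | N,N-dimethyl-1-(3-tricosyl-1H-pyrrol-2-yl)methaniminium chloride | CCCCCCCCCCCCCCCCCCCCCCCc1cc[nH]c1C=[N+](C)C.[Cl-]
F7 | step 1 | 1-(pyridin-4-yl)tricosan-2-one | CCCCCCCCCCCCCCCCCCCCCC(=O)Cc1ccncc1
F8 | step 1 | 4-(2-hydrazinylidenetricosyl)pyridine | CCCCCCCCCCCCCCCCCCCCCC(=NN)Cc1ccncc1
F9 | step 2 | 4-methylpyridine 1-oxide | Cc1cc[n+]([O-])cc1
F10 | step 2 | sodium (1-oxidopyridin-1-ium-4-yl)methanide | [Na]Cc1cc[n+]([O-])cc1
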